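**Plan**

- Retrosynthesis: the last cuts are four benzylic C–O bonds (three benzyl ethers, one benzyl carbonate) and the 4'-O–CH3 bond. Next, the biaryl bond between C3' of ring B of the flavanone and C8 of ring A of the flavone is cut as a dehydrogenative C–H/C–H coupling of two complete flavonoids. The flavanone is then cut at C2–C1' (conjugate arylation of a chromone); the flavone half is apigenin.
- Forward: 5,7-dihydroxychromone is 7-O-methylated and 5-O-protected, ring B is added to C2 (ring C becomes the flavanone), apigenin is perbenzylated, the two flavonoids are joined at the anode, then 4'-O-methylation and one hydrogenolysis follow.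
- Enabling feature: the free 4'-OH on ring B of the flavanone, whose para carbon C1' is occupied by C2, so its phenoxyl radical can only bond through C3' (= C5'); and the C8–H of ring A of the flavone, ortho to O7 and O1 and para to O5.
- Helpers: the benzyl carbonate on O5 (switches ring A of the flavanone off as a competing nucleophile and leaves together with the benzyl ethers) and the free 4'-OH (activating group, methylated after the coupling).
- Stereochemistry: C2 (S) is set in step 3 by ligand-controlled, enantioface-selective aryl transfer to the chromone; no basic step follows, so retro-oxa-Michael racemisation is avoided.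

Key step: step 5

Remark: the new biaryl axis carries three small ortho substituents (OMe, O7, O1) and is taken to rotate freely, so C2 of the flavanone is the only stereo-element to be controlled.

**Route**

Step 1
Reactants: 1 5,7-dihydroxychromone
Product: 2 5-hydroxy-7-methoxychromone
Conditions: MeI (1.1 equiv), K2CO3 (1.2 equiv), acetone, 40 °C
Reagents that add atoms: iodomethane, CI
Why: Williamson O-methylation, in which the 7-OH (para to the pyranone carbonyl and the most acidic) is alkylated while the 5-OH stays free because it is held in a hydrogen bond to C4=O and only a small excess of MeI with a weak base is used.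

Step 2
Reactants: 2 5-hydroxy-7-methoxychromone
Product: 3 benzyl (7-methoxy-4-oxo-4H-chromen-5-yl) carbonate
Conditions: CbzCl (1.5 equiv), Et3N, DMAP (cat.), CH2Cl2, 0 °C to rt
Reagents that add atoms: benzyl chloroformate, O=C(Cl)OCc1ccccc1
Why: DMAP-catalysed O-acylation (carbonate formation) of the chelated 5-OH, which masks the phenol, makes the chromone a better Michael acceptor and will later lower the nucleophilicity of ring A of the flavanone.

Step 3
Reactants: 3 benzyl (7-methoxy-4-oxo-4H-chromen-5-yl) carbonate; 4 (4-hydroxyphenyl)boronic acid (2 equiv)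
Product: 5 benzyl [(2S)-2-(4-hydroxyphenyl)-7-methoxy-4-oxochroman-5-yl] carbonate
Conditions: Pd(OCOCF3)2 (5 mol%), (R)-4-tert-butyl-2-(pyridin-2-yl)-4,5-dihydrooxazole [(R)-t-BuPyOx, 6 mol%], NH4PF6 (30 mol%), H2O (5 equiv), ClCH2CH2Cl, 60 °C
Reagents that add atoms: none
Why: Asymmetric conjugate addition of an arylboronic acid to a chromone with a cationic divalent palladium/pyridine-oxazoline catalyst (Hayashi–Miyaura-type 1,4-addition), in which transmetalation gives an aryl–palladium species that inserts C2=C3 on the enantioface left open by the tert-butyl group and water protonates the palladium enolate; the (R)-ligand is chosen because, by analogy with β-substituted cyclic enones, it should deliver the aryl group to the face that gives 2S, and the neutral medium tolerates the free phenol and the carbonate.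

Step 4
Reactants: 6 apigenin
Product: 7 5,7-bis(benzyloxy)-2-[4-(benzyloxy)phenyl]-4H-chromen-4-one
Conditions: BnBr (4 equiv), K2CO3 (4 equiv), Bu4NI (cat.), DMF, 80 °C
Reagents that add atoms: benzyl bromide, BrCc1ccccc1
Why: Exhaustive Williamson benzylation, in which 7-OH and 4'-OH react readily and the chelated 5-OH follows with excess BnBr at 80 °C; the 5-O-alkyl group is wanted because it steers later substitution of ring A to C8.

Step 5
Reactants: 5 benzyl [(2S)-2-(4-hydroxyphenyl)-7-methoxy-4-oxochroman-5-yl] carbonate; 7 5,7-bis(benzyloxy)-2-[4-(benzyloxy)phenyl]-4H-chromen-4-one (3 equiv, excess recovered)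
Product: 8 benzyl [(2S)-2-{3-[5,7-bis(benzyloxy)-2-(4-(benzyloxy)phenyl)-4-oxo-4H-chromen-8-yl]-4-hydroxyphenyl}-7-methoxy-4-oxochroman-5-yl] carbonate
Conditions: constant-current electrolysis (2.8 mA cm−2, 2.2 F mol−1 based on 5), undivided cell, boron-doped diamond anode, Ni cathode, Bu3NMe+ MeOSO3− (0.09 M), (CF3)2CHOH, 40 °C
Reagents that add atoms: none
Why: Proposed new method: the only free phenol of the pair, the 4'-OH on ring B of 5, should be oxidised at the boron-doped diamond anode to a phenoxyl radical that is solvated by (CF3)2CHOH and carries its spin on C3'/C5' (equivalent) and on C1' (blocked by C2); this radical should form the C3'–C8 bond with ring A of 7, and a second electron transfer with loss of two protons rearomatises both rings while protons are reduced to H2 at the cathode. The closest known reaction type is the anodic dehydrogenative phenol–arene cross-coupling of simple 4-alkylphenols with polyalkoxybenzenes in fluorinated alcohols, which has not been shown with a flavanone as the phenol or a flavone as the arene. No ring is closed and no stereocentre is made: C2 is not involved and sees no base, and the new axis is not configurationally stable. The step needs cross- over homo-coupling, which is secured because 5 is the only partner with a free OH (lowest oxidation potential) while its own ring A is deactivated by the 5-O-carbonate and the C4 ketone, so that the trialkoxylated ring A of 7, used in excess, is the best nucleophile present. It needs C8 over C6 and C3 on 7, which is secured because C8 is ortho to O7 and O1 and para to O5 whereas C6 is buttressed between two benzyloxy groups, the same preference that electrophilic iodination of 5,7-dialkoxyflavones shows. Over-oxidation of product 8 or of the C2–H bond is limited by the hydrogen-bonding solvent and by stopping at about 2 F per mole.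

Step 6
Reactants: 8 benzyl [(2S)-2-{3-[5,7-bis(benzyloxy)-2-(4-(benzyloxy)phenyl)-4-oxo-4H-chromen-8-yl]-4-hydroxyphenyl}-7-methoxy-4-oxochroman-5-yl] carbonate
Product: 9 benzyl [(2S)-2-{3-[5,7-bis(benzyloxy)-2-(4-(benzyloxy)phenyl)-4-oxo-4H-chromen-8-yl]-4-methoxyphenyl}-7-methoxy-4-oxochroman-5-yl] carbonate
Conditions: MeOH (5 equiv), PPh3, DIAD, THF, 0 °C to rt
Reagents that add atoms: methanol, CO
Why: Mitsunobu etherification with methanol, which methylates the only free OH of 8 (4'-OH of ring B) under neutral conditions, so that the base-labile C2 centre (retro-oxa-Michael opening) and the aryl carbonate are not touched.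

Step 7
Reactants: 9 benzyl [(2S)-2-{3-[5,7-bis(benzyloxy)-2-(4-(benzyloxy)phenyl)-4-oxo-4H-chromen-8-yl]-4-methoxyphenyl}-7-methoxy-4-oxochroman-5-yl] carbonate
Product: 10 8-{5-[(2S)-5-hydroxy-7-methoxy-4-oxochroman-2-yl]-2-methoxyphenyl}-5,7-dihydroxy-2-(4-hydroxyphenyl)-4H-chromen-4-one (target)
Conditions: H2 (1 atm), Pd/C (10 wt%), EtOAc/MeOH, rt
Reagents that add atoms: none
Why: Heterogeneous hydrogenolysis of the three benzyl ethers and of the benzyl carbonate (which loses CO2 to free the 5-OH) under neutral conditions that should leave the two methyl ethers, the C2 stereocentre, the flavone C2=C3 bond and both carbonyl groups intact.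

**Compound list**

1 | 5,7-dihydroxychromone | O=c1ccoc2cc(O)cc(O)c12 | starting material
2 | 5-hydroxy-7-methoxychromone | COc1cc(O)c2c(=O)ccoc2c1 | intermediate
3 | benzyl (7-methoxy-4-oxo-4H-chromen-5-yl) carbonate | COc1cc(OC(=O)OCc3ccccc3)c2c(=O)ccoc2c1 | intermediate
4 | (4-hydroxyphenyl)boronic acid | OB(O)c1ccc(O)cc1 | starting material
5 | benzyl [(2S)-2-(4-hydroxyphenyl)-7-methoxy-4-oxochroman-5-yl] carbonate | COc1cc(OC(=O)OCc3ccccc3)c2c(c1)O[C@H](c1ccc(O)cc1)CC2=O | intermediate
6 | apigenin (5,7-dihydroxy-2-(4-hydroxyphenyl)-4H-chromen-4-one) | O=c1cc(-c2ccc(O)cc2)oc2cc(O)cc(O)c12 | starting material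
7 | 5,7-bis(benzyloxy)-2-[4-(benzyloxy)phenyl]-4H-chromen-4-one | O=c1cc(-c2ccc(OCc3ccccc3)cc2)oc2cc(OCc3ccccc3)cc(OCc3ccccc3)c12 | intermediate
8 | benzyl [(2S)-2-{3-[5,7-bis(benzyloxy)-2-(4-(benzyloxy)phenyl)-4-oxo-4H-chromen-8-yl]-4-hydroxyphenyl}-7-methoxy-4-oxochroman-5-yl] carbonate | COc1cc(OC(=O)OCc6ccccc6)c2c(c1)O[C@H](c1ccc(O)c(-c3c(OCc6ccccc6)cc(OCc6ccccc6)c4c(=O)cc(-c5ccc(OCc6ccccc6)cc5)oc34)c1)CC2=O | intermediate
9 | benzyl [(2S)-2-{3-[5,7-bis(benzyloxy)-2-(4-(benzyloxy)phenyl)-4-oxo-4H-chromen-8-yl]-4-methoxyphenyl}-7-methoxy-4-oxochroman-5-yl] carbonate | COc1cc(OC(=O)OCc6ccccc6)c2c(c1)O[C@H](c1ccc(OC)c(-c3c(OCc6ccccc6)cc(OCc6ccccc6)c4c(=O)cc(-c5ccc(OCc6ccccc6)cc5)oc34)c1)CC2=O | intermediate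
10 | 8-{5-[(2S)-5-hydroxy-7-methoxy-4-oxochroman-2-yl]-2-methoxyphenyl}-5,7-dihydroxy-2-(4-hydroxyphenyl)-4H-chromen-4-one | COc1cc(O)c2c(c1)O[C@H](c1ccc(OC)c(-c3c(O)cc(O)c4c(=O)cc(-c5ccc(O)cc5)oc34)c1)CC2=O | target

**Step count**

Total steps: 7. Longest linear sequence: 6 (steps 1, 2, 3, 5, 6, 7 from compound 1); the apigenin branch enters through step 4.

**Steps most likely to fail**

1. Step 5 (anodic cross-coupling). What may go wrong:
- homo-coupling of the phenoxyl radical with ring A of a second molecule of 5;
- bond formation at C6 or C3 of the flavone instead of C8;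
- two-electron over-oxidation with loss of the C2–H (dehydrogenation of ring C and loss of the stereocentre);
- anodic attack on benzylic C–H bonds.

Fallback (known chemistry, Suzuki–Miyaura biaryl coupling; sets out from 7 and 3, comes back at 9). Compound 7 is iodinated at C8 with I2/AgOCOCF3 in CH2Cl2 to give 5,7-bis(benzyloxy)-2-[4-(benzyloxy)phenyl]-8-iodo-4H-chromen-4-one F1. Miyaura borylation (bis(pinacolato)diboron, PdCl2(dppf), KOAc, dioxane, 90 °C) should convert it into 5,7-bis(benzyloxy)-2-[4-(benzyloxy)phenyl]-8-(4,4,5,5-tetramethyl-1,3,2-dioxaborolan-2-yl)-4H-chromen-4-one F2. In parallel, chromone 3 is arylated under the conditions of step 3 with commercial (3-bromo-4-methoxyphenyl)boronic acid (COc1ccc(B(O)O)cc1Br) to give benzyl [(2S)-2-(3-bromo-4-methoxyphenyl)-7-methoxy-4-oxochroman-5-yl] carbonate F3. Coupling of F2 with F3 (Pd(OAc)2, SPhos, CsF, dioxane, 80 °C, non-aqueous to spare the carbonate and C2) should give 9 directly. The 4'-OMe is already in place, so step 6 is not needed.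

2. Step 3 (asymmetric conjugate arylation). What may go wrong: poor enantiofacial discrimination or slow insertion on the electron-rich, peri-substituted chromone, and protodeboronation of the electron-rich boronic acid.

Fallback (sets out from 3 and 4, comes back at 5; the stereocentre then comes from a kinetic resolution instead of the C–C bond formation). Addition of 4 to 3 with the achiral, more active catalyst Pd(OCOCF3)2/2,2'-bipyridine (aqueous AcOH/THF, 50 °C) should give racemic benzyl [2-(4-hydroxyphenyl)-7-methoxy-4-oxochroman-5-yl] carbonate F4. Asymmetric transfer hydrogenation with [Cp*RhCl((R,R)-TsDPEN)] and HCO2H/Et3N in EtOAc, stopped near half conversion, should reduce the 2R ketone to benzyl [(2R,4R)-4-hydroxy-2-(4-hydroxyphenyl)-7-methoxychroman-5-yl] carbonate F5. The unreacted 2S ketone 5 is then separated by chromatography.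

3. Step 7 (global hydrogenolysis). What may go wrong: incomplete cleavage of the hindered benzyl ethers, hydrogenolysis of the benzylic C2–O1 bond of ring C of the flavanone, or reduction of the C4 carbonyl or of the flavone C2=C3 bond.

Fallback (sets out from 9, comes back at 10; Lewis-acid debenzylation instead of reduction). BCl3 with pentamethylbenzene as cation scavenger in CH2Cl2 at −78 °C should cleave the benzyl ethers and the benzyl carbonate. The non-chelated methyl ethers at O7 and O4' should survive at this temperature. Aqueous work-up gives 10; no new compound is made.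

**Further compounds**

F1 | step 5 | 5,7-bis(benzyloxy)-2-[4-(benzyloxy)phenyl]-8-iodo-4H-chromen-4-one | O=c1cc(-c2ccc(OCc3ccccc3)cc2)oc2c(I)c(OCc3ccccc3)cc(OCc3ccccc3)c12
F2 | step 5 | 5,7-bis(benzyloxy)-2-[4-(benzyloxy)phenyl]-8-(4,4,5,5-tetramethyl-1,3,2-dioxaborolan-2-yl)-4H-chromen-4-one | O=c1cc(-c2ccc(OCc3ccccc3)cc2)oc2c(B3OC(C)(C)C(C)(C)O3)c(OCc3ccccc3)cc(OCc3ccccc3)c12
F3 | step 5 | benzyl [(2S)-2-(3-bromo-4-methoxyphenyl)-7-methoxy-4-oxochroman-5-yl] carbonate | COc1cc(OC(=O)OCc3ccccc3)c2c(c1)O[C@H](c1ccc(OC)c(Br)c1)CC2=O
F4 | step 3 | racemic benzyl [2-(4-hydroxyphenyl)-7-methoxy-4-oxochroman-5-yl] carbonate | COc1cc(OC(=O)OCc3ccccc3)c2c(c1)OC(c1ccc(O)cc1)CC2=O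
F5 | step 3 | benzyl [(2R,4R)-4-hydroxy-2-(4-hydroxyphenyl)-7-methoxychroman-5-yl] carbonate | COc1cc(OC(=O)OCc3ccccc3)c2c(c1)O[C@@H](c1ccc(O)cc1)C[C@H]2O
F0 | step 7 | none | none
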